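**Strategy**

The cis C3=C4 ethene unit of the 5,6-dihydropyran-2-one ring, flanked by the C5 methylene and the C2 lactone carbonyl, is treated as acetylene. In one flask, lithium acetylide opens a terminal epoxide (its CH–O carbon is the future C6–O1) to make C4–C5, and the resulting alkyne is metalated and carboxylated with CO2 to make C3–C2. Cis-semihydrogenation then lets O1 close the ring. The epoxide, already carrying three stereocentres, is assembled by a three-component dithiane linchpin union of (R)-1,2-epoxyundecane and twofold-symmetric (2R,4R)-diepoxypentane. The fourth carbinol centre comes from a hydroxyl-directed anti reduction.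

Key step: step 5

Assumption: 1,5-dichloropentane-2,4-dione (5) is taken as a purchasable building block.

Numbering used below: ring O1, C2(=O), C3=C4, C5, C6; side chain C1'–C15'. The open-chain acids 15–18 are numbered from the carboxyl carbon (C5 = future ring C6, C7 = C2', C9 = C4', C11 = C6').

**Route**

Step 1
Reactants: 1 (R)-epichlorohydrin; 2 n-octylmagnesium bromide
Product: 4 (R)-1,2-epoxyundecane, via bromomagnesium chlorohydrin alkoxide 3 (not isolated)
Conditions: CuI (10 mol%), THF, −30 → 0 °C; then NaOH (aq), rt
Reagents that add atoms: none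
Why: Copper-catalysed Grignard opening of the epoxide occurs by SN2 attack at the unsubstituted ring carbon and leaves the C–Cl bond untouched; hydroxide then closes the chlorohydrin alkoxide by intramolecular Williamson displacement, and since the stereocentre is never attacked the (R) configuration is carried over (the chloromethyl arm becomes the new oxirane CH2).

Step 2
Reactants: 5 1,5-dichloropentane-2,4-dione
Product: 6 (2R,4R)-1,5-dichloropentane-2,4-diol
Conditions: H2 (80 atm), [RuCl2((S)-BINAP)]2·NEt3 (0.3 mol%), MeOH, 80 °C; recrystallisation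
Reagents that add atoms: none
Why: Noyori asymmetric hydrogenation of a β-diketone, in which each ketone is reduced through its chelate with the second carbonyl oxygen on the chiral divalent ruthenium diphosphine, so both carbinol centres are set by catalyst control; the (S)-BINAP antipode is chosen for the sense of hydride delivery known for β-keto esters and β-diketones (CIP labels inverted by the chloromethyl groups), and the double reduction should leave the minor sense mainly as the separable meso diol.

Step 3
Reactants: 6 (2R,4R)-1,5-dichloropentane-2,4-diol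
Product: 7 (2R,4R)-1,2:4,5-diepoxypentane
Conditions: KOH (powdered), Et2O, 0 °C → rt
Reagents that add atoms: none
Why: Twofold intramolecular Williamson etherification (3-exo-tet) of the bis-chlorohydrin; the carbinol carbons are not attacked, so both configurations are retained.

Step 4
Reactants: 8 2-(tert-butyldimethylsilyl)-1,3-dithiane; 4 (R)-1,2-epoxyundecane; 7 (2R,4R)-1,2:4,5-diepoxypentane
Product: 12 epoxy alcohol linchpin adduct, via lithiated silyl dithiane 9 (not isolated), via lithium alkoxide 10 (not isolated), via Brook-rearranged dithiane anion 11 (not isolated)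
Conditions: t-BuLi, Et2O, −78 → −45 °C; 4, Et2O, −78 → −25 °C; then 7 (3 equiv), THF/HMPA, −78 → 0 °C; NH4Cl (aq)
Reagents that add atoms: none
Why: Dithiane linchpin coupling with solvent-controlled 1,4-Brook rearrangement (anion relay): lithiated 8 opens 4 at its CH2 carbon, the alkoxide is stable in ether, and HMPA then triggers C-to-O silyl migration that unveils a new dithiane anion, which opens one of the two homotopic oxiranes of excess 7 at CH2; no stereocentre is formed, the three carbinol/oxirane centres are imported unchanged from 4 and 7, and the excess of 7 should suppress a second addition.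

Step 5
Reactants: 12 epoxy alcohol linchpin adduct
Product: 15 dithiane-bearing 5,7-dihydroxy-2-ynoic acid, via alkyne dilithium alkoxide 13 (not isolated), via lithium alkynide 14 (not isolated)
Conditions: LiC≡CH·H2NCH2CH2NH2 (5 equiv), THF/DMPU, 0 °C → rt; then n-BuLi (5 equiv), −78 → −30 °C; CO2 (g), −78 °C → rt; HCl (aq) to pH 3
Reagents that add atoms: lithium acetylide–ethylenediamine complex ([Li]C#C.NCCN); carbon dioxide (O=C=O)
Why: Lithium acetylide opens the terminal epoxide of 12 by SN2 attack at the unsubstituted carbon (future C5), forming the C4–C5 bond and releasing the C6 alkoxide (future O1); the new terminal alkyne is then C-lithiated (pKa about 25, the alkoxides are spectators) and the alkynide adds to CO2, forming the C3–C2 bond, so that acetylene ends up stitched between C5 and the future lactone carbonyl in one flask. Each half is a textbook reaction type (acetylide opening of monosubstituted epoxides; carboxylation of lithium alkynides, the classical entry to 5-hydroxy-2-ynoic acids), and the step is their telescoped three-component version. No ring is closed here; the six-membered lactone closes in step 8 once cis-semihydrogenation has bent the C2–C3–C4–C5 unit. No stereocentre is created: C6 keeps the configuration of the oxirane CH because only the CH2 carbon is attacked, and the other centres are remote. The step needs regioselective attack at CH2 (secured by the steric bias of a monosubstituted oxirane), carboxylation that persists only at carbon (lithium alkyl carbonates formed at the alkoxides lose CO2 on acidification), and survival of the dithiane and the silyl ether, both inert to acetylide and alkyllithium at low temperature.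

Step 6
Reactants: 15 dithiane-bearing 5,7-dihydroxy-2-ynoic acid
Product: 16 9-oxo-5,7-dihydroxy-2-ynoic acid
Conditions: PhI(O2CCF3)2 (1.5 equiv), MeCN/H2O (9:1), 0 °C, 15 min
Reagents that add atoms: water (O)
Why: Oxidative dethioketalisation with a trivalent iodine reagent, in which sulfur is activated as a sulfonium, water adds to the thionium ion and the ketone is released; the conjugated alkyne, the free acid, the hydroxyls and the secondary silyl ether should tolerate the short exposure at 0 °C.

Step 7
Reactants: 16 9-oxo-5,7-dihydroxy-2-ynoic acid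
Product: 17 5,7,9-trihydroxy-2-ynoic acid
Conditions: Me4NBH(OAc)3 (6 equiv), MeCN/AcOH (1:1), −25 °C
Reagents that add atoms: none
Why: Evans–Saksena reduction, in which the C7 hydroxyl exchanges an acetate on boron and hydride is delivered intramolecularly through a chair-like six-membered transition state, setting the new C9 carbinol 1,3-anti to C7 (and thereby 1,3-syn to the C11 silyl ether); the mild acyloxyborohydride should not touch the ynoic acid, and the silyloxy group cannot direct.

Step 8
Reactants: 17 5,7,9-trihydroxy-2-ynoic acid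
Product: 19 silyl-protected dihydropyranone, via (Z)-enoic acid 18 (not isolated)
Conditions: H2 (1 atm), Pd/CaCO3 poisoned with Pb(OAc)2 (Lindlar catalyst), quinoline, EtOAc, rt; filter; then PPTS (cat.), CH2Cl2, rt
Reagents that add atoms: none
Why: Lindlar semihydrogenation adds H2 syn on the poisoned palladium surface, giving the (Z)-enoic acid in which the C5 hydroxyl can reach the carboxyl; acid-catalysed lactonisation (6-exo-trig acyl substitution at C1) then closes the dihydropyranone, the C7 and C9 hydroxyls being able to form only eight- and ten-membered rings.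

Step 9
Reactants: 19 silyl-protected dihydropyranone
Product: 20 (6S)-6-[(2S,4R,6R)-2,4,6-trihydroxypentadecyl]-5,6-dihydro-2H-pyran-2-one
Conditions: HF·pyridine, pyridine/THF, 0 °C → rt
Reagents that add atoms: none
Why: Fluoride-driven cleavage of the secondary silyl ether (strong Si–F bond); the buffered, non-basic medium should avoid both lactone opening and oxa-Michael addition of the side-chain hydroxyl to the enoate.

**Compound list**

1 | (2R)-2-(chloromethyl)oxirane, (R)-epichlorohydrin | ClC[C@H]1CO1 | starting material
2 | n-octylmagnesium bromide | CCCCCCCC[Mg]Br | starting material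
3 | bromomagnesium (2R)-1-chloroundecan-2-olate | ClC[C@H](O[Mg]Br)CCCCCCCCC | intermediate
4 | (2R)-2-nonyloxirane, (R)-1,2-epoxyundecane | CCCCCCCCC[C@@H]1CO1 | intermediate
5 | 1,5-dichloropentane-2,4-dione | ClCC(=O)CC(=O)CCl | starting material
6 | (2R,4R)-1,5-dichloropentane-2,4-diol | ClC[C@H](O)C[C@@H](O)CCl | intermediate
7 | (2R,4R)-1,2:4,5-diepoxypentane, (2R,2'R)-2,2'-methylenebis(oxirane) | C1O[C@@H]1C[C@@H]1CO1 | intermediate
8 | tert-butyl(1,3-dithian-2-yl)dimethylsilane | CC(C)(C)[Si](C)(C)C1SCCCS1 | starting material
9 | tert-butyl(2-lithio-1,3-dithian-2-yl)dimethylsilane | CC(C)(C)[Si](C)(C)C1([Li])SCCCS1 | intermediate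
10 | lithium (2R)-1-{2-[tert-butyl(dimethyl)silyl]-1,3-dithian-2-yl}undecan-2-olate | CCCCCCCCC[C@@H](O[Li])CC1([Si](C)(C)C(C)(C)C)SCCCS1 | intermediate
11 | 2-lithio-2-[(2R)-2-{[tert-butyl(dimethyl)silyl]oxy}undecyl]-1,3-dithiane | CCCCCCCCC[C@@H](O[Si](C)(C)C(C)(C)C)CC1([Li])SCCCS1 | intermediate
12 | (2R)-1-{2-[(2R)-2-{[tert-butyl(dimethyl)silyl]oxy}undecyl]-1,3-dithian-2-yl}-3-[(2R)-oxiran-2-yl]propan-2-ol | CCCCCCCCC[C@@H](O[Si](C)(C)C(C)(C)C)CC1(SCCCS1)C[C@H](O)C[C@@H]1CO1 | intermediate
13 | dilithium alkoxide of (2R,4S)-1-{2-[(2R)-2-{[tert-butyl(dimethyl)silyl]oxy}undecyl]-1,3-dithian-2-yl}hept-6-yne-2,4-diol | CCCCCCCCC[C@@H](O[Si](C)(C)C(C)(C)C)CC1(SCCCS1)C[C@H](O[Li])C[C@@H](O[Li])CC#C | intermediate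
14 | C7-lithio alkynide of 13 (trilithium species) | CCCCCCCCC[C@@H](O[Si](C)(C)C(C)(C)C)CC1(SCCCS1)C[C@H](O[Li])C[C@@H](O[Li])CC#C[Li] | intermediate
15 | (5S,7R)-8-{2-[(2R)-2-{[tert-butyl(dimethyl)silyl]oxy}undecyl]-1,3-dithian-2-yl}-5,7-dihydroxyoct-2-ynoic acid | CCCCCCCCC[C@@H](O[Si](C)(C)C(C)(C)C)CC1(SCCCS1)C[C@H](O)C[C@@H](O)CC#CC(=O)O | intermediate
16 | (5S,7R,11R)-11-{[tert-butyl(dimethyl)silyl]oxy}-5,7-dihydroxy-9-oxoicos-2-ynoic acid | CCCCCCCCC[C@@H](O[Si](C)(C)C(C)(C)C)CC(=O)C[C@H](O)C[C@@H](O)CC#CC(=O)O | intermediate
17 | (5S,7R,9S,11R)-11-{[tert-butyl(dimethyl)silyl]oxy}-5,7,9-trihydroxyicos-2-ynoic acid | CCCCCCCCC[C@@H](O[Si](C)(C)C(C)(C)C)C[C@@H](O)C[C@H](O)C[C@@H](O)CC#CC(=O)O | intermediate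
18 | (2Z,5S,7R,9S,11R)-11-{[tert-butyl(dimethyl)silyl]oxy}-5,7,9-trihydroxyicos-2-enoic acid | CCCCCCCCC[C@@H](O[Si](C)(C)C(C)(C)C)C[C@@H](O)C[C@H](O)C[C@@H](O)C/C=C\C(=O)O | intermediate
19 | (6S)-6-[(2S,4S,6R)-6-{[tert-butyl(dimethyl)silyl]oxy}-2,4-dihydroxypentadecyl]-5,6-dihydro-2H-pyran-2-one | CCCCCCCCC[C@@H](O[Si](C)(C)C(C)(C)C)C[C@@H](O)C[C@H](O)C[C@@H]1CC=CC(=O)O1 | intermediate
20 | (6S)-6-[(2S,4R,6R)-2,4,6-trihydroxypentadecyl]-5,6-dihydro-2H-pyran-2-one | CCCCCCCCC[C@@H](O)C[C@@H](O)C[C@H](O)C[C@@H]1CC=CC(=O)O1 | target

**Step count**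

Total steps: 9. Longest linear sequence: 8 steps (5 → 6 → 7 → 12 → 15 → 16 → 17 → 19 → 20).

**Steps most likely to fail, with fallbacks**

Step 5 (key step). The C-metalation of the newly formed alkyne may stay incomplete in the poly-alkoxide/amine medium. During the slow room-temperature opening, the neighbouring lithium alkoxide may also attack the oxirane intramolecularly. The fallback sets out from 12 and separates the two bond formations under Lewis-acid control. Lithium (trimethylsilyl)acetylide with BF3·OEt2 in THF at −78 °C (Yamaguchi–Hirao opening) should give (2R,4S)-1-{2-[(2R)-2-{[tert-butyl(dimethyl)silyl]oxy}undecyl]-1,3-dithian-2-yl}-7-(trimethylsilyl)hept-6-yne-2,4-diol F1. Fluoride-triggered desilylative carboxylation of F1 (CsF, CO2 at 1 atm, DMSO, rt, then acidification) returns to the route at 15.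

Step 4. The relay anion may add a second time to the remaining oxirane of the product, or the Brook migration may occur too early or incompletely, scrambling which epoxide is attacked. The fallback sets out from 4 and builds the same anion stepwise. 1,3-Dithiane (C1CSCSC1) is lithiated with n-BuLi in THF to 2-lithio-1,3-dithiane F2, which opens 4 to give (2R)-1-(1,3-dithian-2-yl)undecan-2-ol F3. Silylation (TBSCl, imidazole, DMF) gives tert-butyl{[(2R)-1-(1,3-dithian-2-yl)undecan-2-yl]oxy}dimethylsilane F4. Deprotonation of F4 with t-BuLi in THF/HMPA at −78 °C gives anion 11 directly, which is added slowly to excess 7; the route is rejoined at 12.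

Step 7. Reversible hemiketal formation between the C9 ketone and the free C5 hydroxyl may slow the directed hydride delivery and erode facial selectivity. The fallback sets out from 16 and closes the ring first, so that the C5 oxygen is locked in the lactone. Lindlar semihydrogenation (H2, Pd/CaCO3 poisoned with Pb(OAc)2, quinoline) should give (2Z,5S,7R,11R)-11-{[tert-butyl(dimethyl)silyl]oxy}-5,7-dihydroxy-9-oxoicos-2-enoic acid F5. PPTS then lactonises it to the keto lactone (6S)-6-[(2R,6R)-6-{[tert-butyl(dimethyl)silyl]oxy}-2-hydroxy-4-oxopentadecyl]-5,6-dihydro-2H-pyran-2-one F6. Evans–Saksena reduction of F6 (Me4NBH(OAc)3, MeCN/AcOH, −25 °C), directed by the C2' hydroxyl, returns to the route at 19.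

**Further compounds**

F1 | step 5 | (2R,4S)-1-{2-[(2R)-2-{[tert-butyl(dimethyl)silyl]oxy}undecyl]-1,3-dithian-2-yl}-7-(trimethylsilyl)hept-6-yne-2,4-diol | CCCCCCCCC[C@@H](O[Si](C)(C)C(C)(C)C)CC1(SCCCS1)C[C@H](O)C[C@@H](O)CC#C[Si](C)(C)C
F2 | step 4 | 2-lithio-1,3-dithiane | [Li]C1SCCCS1
F3 | step 4 | (2R)-1-(1,3-dithian-2-yl)undecan-2-ol | CCCCCCCCC[C@@H](O)CC1SCCCS1
F4 | step 4 | tert-butyl{[(2R)-1-(1,3-dithian-2-yl)undecan-2-yl]oxy}dimethylsilane | CCCCCCCCC[C@@H](O[Si](C)(C)C(C)(C)C)CC1SCCCS1
F5 | step 7 | (2Z,5S,7R,11R)-11-{[tert-butyl(dimethyl)silyl]oxy}-5,7-dihydroxy-9-oxoicos-2-enoic acid | CCCCCCCCC[C@@H](O[Si](C)(C)C(C)(C)C)CC(=O)C[C@H](O)C[C@@H](O)C/C=C\C(=O)O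
F6 | step 7 | (6S)-6-[(2R,6R)-6-{[tert-butyl(dimethyl)silyl]oxy}-2-hydroxy-4-oxopentadecyl]-5,6-dihydro-2H-pyran-2-one | CCCCCCCCC[C@@H](O[Si](C)(C)C(C)(C)C)CC(=O)C[C@H](O)C[C@@H]1CC=CC(=O)O1
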